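**Remarks on the chemistry.** Atoms carry germacrane numbers throughout: ring C1–C10, lactone carbons C11 (α), C12 (C=O) and C13 (exocyclic CH2), C14 on C10, C15 on C4. In step 12 the ligand enantiomer is chosen on the assumption that divinylzinc follows the Si-face preference this ligand series shows with dialkylzincs; if it does not, the antipodal ligand is used. PMB = 4-methoxybenzyl, TBS = tert-butyldimethylsilyl.

## Analysis of the target

CNP0312458.1 (35) is a germacranolide: a cyclodeca-1(10),4-diene trans-fused at C6/C7 to an α-methylene-γ-butyrolactone (O on C6, C11=C13H2, C12=O). It carries a free hydroxyl on C8, an isobutyryloxymethyl group (C14) on C10 and an acetoxymethyl group (C15) on C4. On both trisubstituted olefins the CH2O substituent is trans to the next ring carbon, so the ring carbons are cis (C3/C6 on C4=C5, C9/C2 on C1=C10); by CIP both are E. The three stereocentres are contiguous, (6R,7R,8R): H6 and H7 are trans, and the C8 hydroxyl is syn to C6 when C9–C8–C7–C11 is drawn as a zigzag. The sensitive groups are the α-methylene lactone (a Michael acceptor), two different primary allylic esters that must be neither exchanged nor ionised, and the C8 hydroxyl, which under base can translactonise onto C12 or accept a migrating acyl group. The difficulty is threefold: a ten-membered ring with two ring-cis trisubstituted olefins, four oxygenated carbons (C8, C12, C14, C15) in four different states, and a C8 configuration that has to be set next to the lactone without protecting-group traffic at the end. The strategy rests on the unit C8(OH)–C7–C11(=C13H2)–C12(=O)–O: a homoallylic alcohol whose allyl part is a 2-carbonyl-allyl group. That is what a 3-(metallomethyl)butenolide leaves behind when its γ-carbon C7 adds to a C8 aldehyde, and because C7–C8 is a ring bond, the addition can also close the ring.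

## Retrosynthetic reasoning

**C7–C8 (35 ⇒ 34).** Cutting this bond removes the ring, two stereocentres and the exocyclic methylene at once and leaves the stannylmethyl butenolide aldehyde 34, in which both esters and the lactone are already in place. No other ring bond lets the last step deliver the free C8 hydroxyl and the methylene lactone without later deprotection. The forward reaction is a Lewis-acid SE2′ addition; it has to favour cyclisation, attack the butenolide face anti to C5, and select one aldehyde face.

**Functional-group adjustments (34 ⇒ 33 ⇒ 31 ⇒ 30).** The aldehyde is made last, from alcohol 33, so that only one operation is run with both tin and aldehyde present. The C13–Sn bond comes from the C13–Br bond of 31 with hexabutylditin 32, and 31 from silyl ether 30. Tin is introduced after the desilylation so that no acid or fluoride meets the stannane.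

**C7=C11 and the C6–O ester bond (30 ⇒ 29 ⇒ 27 + 28).** The butenolide is opened at its double bond (ring-closing metathesis) and at the ester linkage. This reduces the lactone to the secondary alcohol 27 carrying a vinyl group, and to the commercial acid 28, which already holds C11, C12 and C13 with the bromide. The ring is closed only after all basic steps, because H6 of the butenolide is both allylic and γ to the carbonyl and would epimerise.

**C6–C7 (27 ⇒ 23 + 24).** A vinyl nucleophile (from 24) added to enal 23 sets C6 by catalyst control. An enal is a good substrate for this, and the stereocentre is created late enough that nothing afterwards can scramble it except the butenolide acidity already guarded against.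

**Oxygen pattern at C6 and C15 (23 ⇒ 21 ⇒ 20 ⇒ 19).** C6 is raised to the aldehyde by allylic oxidation, and the C15 PMB ether is exchanged for the acetate (with 22) while C14 is already an isobutyrate and C8 a silyl ether. After this point no hydroxyl needs differentiating.

**C3–C4 (19 ⇒ 5 + 17).** An sp2–sp3 coupling at C4 joins two fragments of similar size with retention of olefin geometry. The alkenyl iodide 5 supplies C4=C5 with C6 and C15; the borane 18, from hydroboration of the terminal olefin of diene 17, supplies C3 to C1=C10 with C14 and C8.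

**Fragment 5 (5 ⇒ 3 ⇒ 1 + 2).** An anti hydrometalation–iodination of the mono-PMB ether 3 of diol 1 fixes the geometry of C4=C5: iodine (later C3) cis to C6 and the C15 oxygen trans.

**C1=C10 (17 ⇒ 15 ⇒ 14 ⇒ 12 + 13; 12 ⇒ 8 + 9; 8 ⇒ 6 + 7).** A Wittig reaction of the α-substituted ester ylide 12 with acrolein 13 gives the E enoate 14, which places C9 cis to C2. The ylide carries C8 as a silyl ether and C14 as the ester carbon, so the two oxygens are distinct from the start and reduction/acylation delivers the isobutyrate without any selective protection.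

## Alternatives that were turned down

**Alternative 1:** The disconnection cuts C5–C6 and C3–C4, so that C4=C5 is assembled from an aldehyde carbon (C6), the two carbons of a protected propargylic alcohol and an sp3 organozinc carbon (C3). Forward, zerovalent nickel, Ni(cod)2, would couple the three partners with both new bonds on the same face of the alkyne, giving the open-chain allylic alcohol A1.
- For it: the ring-cis C4=C5 geometry follows directly from syn addition, and C7 and C8 are set beforehand on an acyclic aldehyde by dependable chemistry. On the security of C8 it is stronger than the chosen route.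
- Against it: no ring is closed, and A1 stops at C9. C10 with C14, the second trisubstituted olefin, the macrocyclisation, the lactonisation and the α-methylenation all remain, with the hardest bond construction still open.
- Mechanistic doubts: an alkylzinc with β-hydrogens can transfer hydride instead of carbon, which puts H on C4, and the C6 configuration depends on 1,2-induction from an α-branched aldehyde.
- Comparison: the chosen strategy offers, in place of the early fixing of C8, a last step that forms ring, methylene lactone, C7 and C8 together with nothing left to do.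

**Alternative 2:** The disconnection reconnects C4 and C8 so that the ten-membered ring is hidden in a fused five–seven bicycle. Forward, KN(SiMe3)2 would form the C8 alkoxide, which expels a C5 sulfonate with cleavage of C4–C8 to give dienone A2.
- For it: the medium ring is unveiled without any entropic cost or high dilution, and the C4=C5 geometry is dictated stereospecifically by the antiperiplanar arrangement. On reliability of ring formation it is stronger than the chosen route.
- Against it: five stereocentres must be built on the bicycle and three of them are destroyed. In A2 the C8 carbonyl then has to be reduced selectively on a flexible ring, with C7 epimerisable next to it and C1=C10 able to move into conjugation.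
- Step economy: C15 must go from ester to acetoxymethyl, C12 from an ether to the lactone carbonyl and C14 from silyl ether to isobutyrate, at least eight operations after the key step.
- Comparison: the chosen strategy gives up the guaranteed ring opening but ends at its key step and sets C8 in the bond-forming event itself.

**Alternative 3:** The disconnection cuts C9–C10. Forward, cathodic reduction with NiBr2(dme) and 2,2'-bipyridine would turn a C9 redox-active ester into a primary radical and couple it with a tethered C10 alkenyl iodide, closing the ring to lactone A3.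
- For it: all three stereocentres and the trans-lactone exist before the ring is closed, the radical does not care about polar groups, and the alkenyl iodide geometry is retained. On stereochemical certainty it is as strong as or stronger than the chosen route.
- Against it: a primary radical must be captured by an alkenyl–nickel species in the same molecule at the dilution a ten-membered ring demands, where hydrogen abstraction and intermolecular coupling compete, and the 1,1-disubstituted alkenyl iodide is hindered.
- Step economy: A3 still lacks C13 and carries three protected oxygens, so methylenation, three deprotections and two different acylations follow, six to seven steps.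
- Comparison: the chosen strategy creates the methylene by the cyclisation and needs no step after it, at the price of leaving C8 to the transition state.

Key step: step 18

## Route

**Step 1**
Reactants: 1 but-2-yne-1,4-diol; 2 4-methoxybenzyl chloride
Product: 3 4-[(4-methoxybenzyl)oxy]but-2-yn-1-ol
Conditions: NaH (1 equiv), 1 (3 equiv), 2 (1 equiv), n-Bu4NI (cat.), THF/DMF, 0 °C → rt
Reagents that add atoms: 4-methoxybenzyl chloride (2), COc1ccc(CCl)cc1
Why: Williamson monoetherification; the excess of the cheap diol keeps dialkylation low.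

**Step 2**
Reactants: 3 4-[(4-methoxybenzyl)oxy]but-2-yn-1-ol
Product: 5 (2Z)-3-iodo-4-[(4-methoxybenzyl)oxy]but-2-en-1-ol, via cyclic alkenylaluminate 4 (not isolated)
Conditions: NaAlH2(OCH2CH2OMe)2, THF, 0 °C → rt; then I2, THF, −78 → 0 °C; aq. Na2S2O3, Rochelle salt
Reagents that add atoms: iodine, II
Why: trans-Hydroalumination of the propargylic alkoxide delivers hydride to the near alkyne carbon (C5) and aluminium to C4 in a five-membered aluminate; iodinolysis with retention gives the Z iodide. Iodine (the later C3 position) is thus cis to C6 and the C15 oxygen trans to it, as C4=C5 of the target requires.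

**Step 3**
Reactants: 6 (3-bromopropoxy)(tert-butyl)dimethylsilane; 7 triphenylphosphine
Product: 8 {3-[(tert-butyldimethylsilyl)oxy]propyl}triphenylphosphonium bromide
Conditions: MeCN, reflux
Reagents that add atoms: triphenylphosphine (7), c1ccc(cc1)P(c1ccccc1)c1ccccc1
Why: SN2 quaternisation of the phosphine by a primary bromide.

**Step 4**
Reactants: 8 {3-[(tert-butyldimethylsilyl)oxy]propyl}triphenylphosphonium bromide; 9 ethyl chloroformate
Product: 12 ethyl 4-[(tert-butyldimethylsilyl)oxy]-2-(triphenylphosphoranylidene)butanoate, via phosphonium ylide 10 (not isolated), via acylphosphonium chloride 11 (not isolated)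
Conditions: NaN(SiMe3)2 (1 equiv), THF, −78 °C; 9, −78 → 0 °C; NaN(SiMe3)2 (1 equiv), 0 °C
Reagents that add atoms: ethyl chloroformate (9), CCOC(Cl)=O
Why: C-Acylation of a non-stabilised ylide by a chloroformate, then deprotonation of the α-ester phosphonium salt, gives the ester-stabilised ylide. It holds C8 as a silyl ether and C14 as the ester carbon, so the two are never equivalent.

**Step 5**
Reactants: 12 ethyl 4-[(tert-butyldimethylsilyl)oxy]-2-(triphenylphosphoranylidene)butanoate; 13 acrolein
Product: 14 ethyl (2E)-2-{2-[(tert-butyldimethylsilyl)oxy]ethyl}penta-2,4-dienoate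
Conditions: 13 (1.5 equiv), BHT (trace), CH2Cl2, 0 °C → rt
Reagents that add atoms: acrolein (13), C=CC=O
Why: Wittig olefination with an α-substituted ester-stabilised ylide is reversible up to the oxaphosphetane and gives the E enoate. The ester carbon (C14) ends trans and the C9 chain cis to the vinyl group (C2), the geometry of C1=C10.

**Step 6**
Reactants: 14 ethyl (2E)-2-{2-[(tert-butyldimethylsilyl)oxy]ethyl}penta-2,4-dienoate
Product: 15 (2E)-2-{2-[(tert-butyldimethylsilyl)oxy]ethyl}penta-2,4-dien-1-ol
Conditions: i-Bu2AlH (2.2 equiv), CH2Cl2, −78 °C; Rochelle salt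
Reagents that add atoms: none
Why: 1,2-Reduction of the conjugated ester to the allylic alcohol; the silyl ether and the diene are not affected at low temperature.

**Step 7**
Reactants: 15 (2E)-2-{2-[(tert-butyldimethylsilyl)oxy]ethyl}penta-2,4-dien-1-ol; 16 2-methylpropanoyl chloride
Product: 17 (2E)-2-{2-[(tert-butyldimethylsilyl)oxy]ethyl}penta-2,4-dien-1-yl 2-methylpropanoate
Conditions: 16, pyridine, DMAP (cat.), CH2Cl2, 0 °C
Reagents that add atoms: 2-methylpropanoyl chloride (16), CC(C)C(Cl)=O
Why: Acylation of the only free hydroxyl puts the isobutyrate on C14 before any other alcohol exists.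

**Step 8**
Reactants: 17 (2E)-2-{2-[(tert-butyldimethylsilyl)oxy]ethyl}penta-2,4-dien-1-yl 2-methylpropanoate; 5 (2Z)-3-iodo-4-[(4-methoxybenzyl)oxy]but-2-en-1-ol
Product: 19 (2E,6E)-8-hydroxy-6-{[(4-methoxybenzyl)oxy]methyl}-2-{2-[(tert-butyldimethylsilyl)oxy]ethyl}octa-2,6-dien-1-yl 2-methylpropanoate, via B-alkyl-9-BBN borane 18 (not isolated)
Conditions: 9-BBN (1.0 equiv on 17), THF, 0 °C → rt; then 5, PdCl2(dppf) (5 mol %), AsPh3, Cs2CO3, DMF/THF/H2O, rt
Reagents that add atoms: none
Why: 9-BBN adds to the terminal, monosubstituted olefin of the diene (boron on C3) and leaves the hindered trisubstituted one. The B-alkyl Suzuki–Miyaura coupling with the alkenyl iodide goes with retention, so C3 takes the place of iodine cis to C6. Carbonate at room temperature tolerates the ester, the silyl ether and the free allylic alcohol.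

**Step 9**
Reactants: 19 (2E,6E)-8-hydroxy-6-{[(4-methoxybenzyl)oxy]methyl}-2-{2-[(tert-butyldimethylsilyl)oxy]ethyl}octa-2,6-dien-1-yl 2-methylpropanoate
Product: 20 (2E,6E)-6-{[(4-methoxybenzyl)oxy]methyl}-8-oxo-2-{2-[(tert-butyldimethylsilyl)oxy]ethyl}octa-2,6-dien-1-yl 2-methylpropanoate
Conditions: MnO2 (activated, excess), CH2Cl2, rt
Reagents that add atoms: none
Why: Chemoselective oxidation of the primary allylic alcohol under neutral conditions, which should keep the geometry of the β,β-disubstituted enal.

**Step 10**
Reactants: 20 (2E,6E)-6-{[(4-methoxybenzyl)oxy]methyl}-8-oxo-2-{2-[(tert-butyldimethylsilyl)oxy]ethyl}octa-2,6-dien-1-yl 2-methylpropanoate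
Product: 21 (2E,6E)-6-(hydroxymethyl)-8-oxo-2-{2-[(tert-butyldimethylsilyl)oxy]ethyl}octa-2,6-dien-1-yl 2-methylpropanoate
Conditions: DDQ (1.2 equiv), CH2Cl2/pH 7 buffer, 0 °C
Reagents that add atoms: none
Why: Oxidative PMB cleavage by benzylic hydride abstraction and hydrolysis; the silyl ether and ester are untouched. The freed hydroxymethyl group is trans to the formyl group and cannot form a lactol.

**Step 11**
Reactants: 21 (2E,6E)-6-(hydroxymethyl)-8-oxo-2-{2-[(tert-butyldimethylsilyl)oxy]ethyl}octa-2,6-dien-1-yl 2-methylpropanoate; 22 acetic anhydride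
Product: 23 (2E,6E)-6-(acetoxymethyl)-8-oxo-2-{2-[(tert-butyldimethylsilyl)oxy]ethyl}octa-2,6-dien-1-yl 2-methylpropanoate
Conditions: 22, pyridine, CH2Cl2, 0 °C → rt
Reagents that add atoms: acetic anhydride (22), CC(=O)OC(C)=O
Why: Acetylation of the primary allylic alcohol puts the C15 acetate in place; a weak base without nucleophilic catalyst spares the enal geometry.

**Step 12**
Reactants: 23 (2E,6E)-6-(acetoxymethyl)-8-oxo-2-{2-[(tert-butyldimethylsilyl)oxy]ethyl}octa-2,6-dien-1-yl 2-methylpropanoate; 24 vinylmagnesium bromide
Product: 27 (2E,6E,8S)-6-(acetoxymethyl)-8-hydroxy-2-{2-[(tert-butyldimethylsilyl)oxy]ethyl}deca-2,6,9-trien-1-yl 2-methylpropanoate, via divinylzinc 25 (not isolated), via vinylzinc alkoxide 26 (not isolated)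
Conditions: 24, ZnCl2 (0.5 equiv), Et2O, 0 °C; 1,4-dioxane, filter; then (−)-MIB (10 mol %), 23, toluene, −30 → 0 °C; aq. NH4Cl
Reagents that add atoms: vinylmagnesium bromide (24), C=C[Mg]Br
Why: Catalytic enantioselective alkenylzinc addition to an aldehyde: the zinc aminoalkoxide of the ligand delivers a vinyl group to the Si face of the enal carbonyl. This sets C6 as S, the spatial arrangement that is named 6R once C7 outranks C5. Organozinc reagents leave the acetate and the isobutyrate alone.

**Step 13**
Reactants: 27 (2E,6E,8S)-6-(acetoxymethyl)-8-hydroxy-2-{2-[(tert-butyldimethylsilyl)oxy]ethyl}deca-2,6,9-trien-1-yl 2-methylpropanoate; 28 2-(bromomethyl)prop-2-enoic acid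
Product: 29 (2E,6E,8S)-6-(acetoxymethyl)-8-{[2-(bromomethyl)prop-2-enoyl]oxy}-2-{2-[(tert-butyldimethylsilyl)oxy]ethyl}deca-2,6,9-trien-1-yl 2-methylpropanoate
Conditions: 28, N,N'-diisopropylcarbodiimide, DMAP (5 mol %), CH2Cl2, −20 → 0 °C
Reagents that add atoms: 2-(bromomethyl)prop-2-enoic acid (28), C=C(CBr)C(=O)O
Why: Steglich esterification with retention at C6 brings in C11, C12 and C13 with the bromide already on C13. Low temperature and little DMAP limit attack of the amine on the allylic bromide.

**Step 14**
Reactants: 29 (2E,6E,8S)-6-(acetoxymethyl)-8-{[2-(bromomethyl)prop-2-enoyl]oxy}-2-{2-[(tert-butyldimethylsilyl)oxy]ethyl}deca-2,6,9-trien-1-yl 2-methylpropanoate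
Product: 30 (2E,6E)-6-(acetoxymethyl)-7-[(2R)-4-(bromomethyl)-5-oxo-2,5-dihydrofuran-2-yl]-2-{2-[(tert-butyldimethylsilyl)oxy]ethyl}hepta-2,6-dien-1-yl 2-methylpropanoate
Conditions: second-generation Grubbs catalyst (5–10 mol %), CH2Cl2 (0.005 M), 40 °C
Reagents that add atoms: none
Why: Ring-closing metathesis: the catalyst loads on the monosubstituted C7 vinyl group and closes the five-membered ring onto the 1,1-disubstituted acrylate olefin, forming C7=C11. C1=C10, an acyloxymethyl-substituted trisubstituted olefin of the least reactive class toward ruthenium alkylidenes, could only close a seven-membered ring and should stay a spectator. C6 is not touched; its descriptor changes to R only by priority.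

**Step 15**
Reactants: 30 (2E,6E)-6-(acetoxymethyl)-7-[(2R)-4-(bromomethyl)-5-oxo-2,5-dihydrofuran-2-yl]-2-{2-[(tert-butyldimethylsilyl)oxy]ethyl}hepta-2,6-dien-1-yl 2-methylpropanoate
Product: 31 (2E,6E)-6-(acetoxymethyl)-7-[(2R)-4-(bromomethyl)-5-oxo-2,5-dihydrofuran-2-yl]-2-(2-hydroxyethyl)hepta-2,6-dien-1-yl 2-methylpropanoate
Conditions: aq. HF (48 %), MeCN, 0 °C
Reagents that add atoms: none
Why: Acidic fluoride cleavage of the primary silyl ether without amine or basic fluoride, which neither the allylic bromide nor the acidic H6 of the butenolide would tolerate.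

**Step 16**
Reactants: 31 (2E,6E)-6-(acetoxymethyl)-7-[(2R)-4-(bromomethyl)-5-oxo-2,5-dihydrofuran-2-yl]-2-(2-hydroxyethyl)hepta-2,6-dien-1-yl 2-methylpropanoate; 32 hexabutylditin
Product: 33 (2E,6E)-6-(acetoxymethyl)-2-(2-hydroxyethyl)-7-{(2R)-5-oxo-4-[(tributylstannyl)methyl]-2,5-dihydrofuran-2-yl}hepta-2,6-dien-1-yl 2-methylpropanoate
Conditions: 32 (1.2 equiv), Pd2(dba)3 (2.5 mol %), THF, 0 °C → rt; neutral alumina
Reagents that add atoms: hexabutylditin (32), CCCC[Sn](CCCC)(CCCC)[Sn](CCCC)(CCCC)CCCC
Why: Palladium-catalysed stannylation of an allylic bromide: zerovalent palladium inserts into C13–Br far faster than into allylic carboxylates when no phosphine is present, and the distannane transmetalates. Reductive elimination at the unhindered primary terminus keeps the olefin in the ring. The medium is neutral, so C6 is safe.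

**Step 17**
Reactants: 33 (2E,6E)-6-(acetoxymethyl)-2-(2-hydroxyethyl)-7-{(2R)-5-oxo-4-[(tributylstannyl)methyl]-2,5-dihydrofuran-2-yl}hepta-2,6-dien-1-yl 2-methylpropanoate
Product: 34 (2E,6E)-6-(acetoxymethyl)-2-(2-oxoethyl)-7-{(2R)-5-oxo-4-[(tributylstannyl)methyl]-2,5-dihydrofuran-2-yl}hepta-2,6-dien-1-yl 2-methylpropanoate
Conditions: Dess–Martin periodinane (1.3 equiv), NaHCO3, CH2Cl2, 0 °C; used without chromatography
Reagents that add atoms: none
Why: Dess–Martin oxidation of the primary alcohol under bicarbonate buffering; non-nucleophilic, near-neutral conditions are chosen so that the β,γ-unsaturated aldehyde does not isomerise and the allylstannane is not protonated.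

**Step 18**
Reactants: 34 (2E,6E)-6-(acetoxymethyl)-2-(2-oxoethyl)-7-{(2R)-5-oxo-4-[(tributylstannyl)methyl]-2,5-dihydrofuran-2-yl}hepta-2,6-dien-1-yl 2-methylpropanoate
Product: 35 CNP0312458.1, [(3aR,4R,6E,10E,11aR)-10-(acetoxymethyl)-4-hydroxy-3-methylidene-2-oxo-2,3,3a,4,5,8,9,11a-octahydrocyclodeca[b]furan-6-yl]methyl 2-methylpropanoate (germacrane numbering 6R,7R,8R)
Conditions: BF3·OEt2 (2–3 equiv), CH2Cl2, slow addition of 34 (final 0.002 M), −78 → −40 °C; cold aq. NaHCO3
Reagents that add atoms: none
Why: Proposed new method: BF3 binds the C8 aldehyde, and the 2-carbonyl allylstannane, whose C13–Sn bond is aligned with the C7=C11 π bond, attacks it through its γ-carbon C7 anti to tin (SE2′) in an open transition state; tin leaves as Bu3SnF and the double bond moves to C11=C13, so the C7–C8 bond, the exocyclic methylene and the free C8 hydroxyl appear in one event. The closest known reactions are the BF3-promoted additions of 2-(alkoxycarbonyl)allylstannanes to aldehydes and the Lewis-acid allylstannane–aldehyde macrocyclisations; neither has been run with a γ-substituted stannane that is part of a butenolide, nor to close a ten-membered ring. The ring closes in the 10-exo-trig mode at the aldehyde carbon (the carbonyl oxygen ends outside the ring), with the two ring-cis olefins and the planar butenolide folding the chain. C7 is set by C6: C8 should bond to the butenolide face opposite the C5 substituent, which gives the trans-fused lactone (7R) and lets the C5–C6–C7–C8 segment take the staggered arrangement a ten-membered ring prefers. C8 is set by the choice of aldehyde face: in the open, non-chelated transition state C9 should avoid the C6 substituent, the arrangement that gives syn homoallylic alcohols from γ-substituted allylstannanes and here 8R; this is the one element the substrate does not enforce. The step needs cyclisation over oligomerisation (slow addition, high dilution), attack by the stannane rather than by the less nucleophilic acyloxymethyl-substituted olefins, and γ- over α-attack, which is inherent to SE2′; the esters and the lactone should not react with BF3·OEt2 at −78 °C, and a cold quench avoids translactonisation of the new C8 alkoxide onto C12.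

## Compound list

1 | but-2-yne-1,4-diol | OCC#CCO | starting material
2 | 4-methoxybenzyl chloride | COc1ccc(CCl)cc1 | starting material
3 | 4-[(4-methoxybenzyl)oxy]but-2-yn-1-ol | OCC#CCOCc1ccc(OC)cc1 | intermediate
4 | cyclic sodium alkenylaluminate from trans-hydroalumination of 3 (Al on C4 and on the C6 oxygen) | [Na+].COCCO[Al-]1(OCCOC)OCC=C1COCc1ccc(OC)cc1 | intermediate (not isolated)
5 | (2Z)-3-iodo-4-[(4-methoxybenzyl)oxy]but-2-en-1-ol | OC/C=C(\I)COCc1ccc(OC)cc1 | intermediate
6 | (3-bromopropoxy)(tert-butyl)dimethylsilane | BrCCCO[Si](C)(C)C(C)(C)C | starting material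
7 | triphenylphosphine | c1ccc(cc1)P(c1ccccc1)c1ccccc1 | starting material
8 | {3-[(tert-butyldimethylsilyl)oxy]propyl}triphenylphosphonium bromide | [Br-].CC(C)(C)[Si](C)(C)OCCC[P+](c1ccccc1)(c1ccccc1)c1ccccc1 | intermediate
9 | ethyl chloroformate | CCOC(Cl)=O | starting material
10 | {3-[(tert-butyldimethylsilyl)oxy]propylidene}triphenylphosphorane | CC(C)(C)[Si](C)(C)OCCC=P(c1ccccc1)(c1ccccc1)c1ccccc1 | intermediate (not isolated)
11 | {3-[(tert-butyldimethylsilyl)oxy]-1-(ethoxycarbonyl)propyl}triphenylphosphonium chloride | [Cl-].CCOC(=O)C(CCO[Si](C)(C)C(C)(C)C)[P+](c1ccccc1)(c1ccccc1)c1ccccc1 | intermediate (not isolated)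
12 | ethyl 4-[(tert-butyldimethylsilyl)oxy]-2-(triphenylphosphoranylidene)butanoate | CCOC(=O)C(CCO[Si](C)(C)C(C)(C)C)=P(c1ccccc1)(c1ccccc1)c1ccccc1 | intermediate
13 | acrolein | C=CC=O | starting material
14 | ethyl (2E)-2-{2-[(tert-butyldimethylsilyl)oxy]ethyl}penta-2,4-dienoate | CC(C)(C)[Si](C)(C)OCC/C(C(=O)OCC)=C\C=C | intermediate
15 | (2E)-2-{2-[(tert-butyldimethylsilyl)oxy]ethyl}penta-2,4-dien-1-ol | CC(C)(C)[Si](C)(C)OCC/C(CO)=C\C=C | intermediate
16 | 2-methylpropanoyl chloride | CC(C)C(Cl)=O | starting material
17 | (2E)-2-{2-[(tert-butyldimethylsilyl)oxy]ethyl}penta-2,4-dien-1-yl 2-methylpropanoate | CC(C)(C)[Si](C)(C)OCC/C(COC(=O)C(C)C)=C\C=C | intermediate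
18 | B-alkyl-9-BBN borane from 17 (boron on C3) | CC(C)(C)[Si](C)(C)OCC/C(COC(=O)C(C)C)=C\CCB1C2CCCC1CCC2 | intermediate (not isolated)
19 | (2E,6E)-8-hydroxy-6-{[(4-methoxybenzyl)oxy]methyl}-2-{2-[(tert-butyldimethylsilyl)oxy]ethyl}octa-2,6-dien-1-yl 2-methylpropanoate | CC(C)(C)[Si](C)(C)OCC/C(COC(=O)C(C)C)=C\CC/C(COCc1ccc(OC)cc1)=C\CO | intermediate
20 | (2E,6E)-6-{[(4-methoxybenzyl)oxy]methyl}-8-oxo-2-{2-[(tert-butyldimethylsilyl)oxy]ethyl}octa-2,6-dien-1-yl 2-methylpropanoate | CC(C)(C)[Si](C)(C)OCC/C(COC(=O)C(C)C)=C\CC/C(COCc1ccc(OC)cc1)=C\C=O | intermediate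
21 | (2E,6E)-6-(hydroxymethyl)-8-oxo-2-{2-[(tert-butyldimethylsilyl)oxy]ethyl}octa-2,6-dien-1-yl 2-methylpropanoate | CC(C)(C)[Si](C)(C)OCC/C(COC(=O)C(C)C)=C\CC/C(CO)=C\C=O | intermediate
22 | acetic anhydride | CC(=O)OC(C)=O | starting material
23 | (2E,6E)-6-(acetoxymethyl)-8-oxo-2-{2-[(tert-butyldimethylsilyl)oxy]ethyl}octa-2,6-dien-1-yl 2-methylpropanoate | CC(C)(C)[Si](C)(C)OCC/C(COC(=O)C(C)C)=C\CC/C(COC(C)=O)=C\C=O | intermediate
24 | vinylmagnesium bromide | C=C[Mg]Br | starting material
25 | divinylzinc | C=C[Zn]C=C | intermediate (not isolated)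
26 | vinylzinc alkoxide of 27 | CC(C)(C)[Si](C)(C)OCC/C(COC(=O)C(C)C)=C\CC/C(COC(C)=O)=C\[C@H](C=C)O[Zn]C=C | intermediate (not isolated)
27 | (2E,6E,8S)-6-(acetoxymethyl)-8-hydroxy-2-{2-[(tert-butyldimethylsilyl)oxy]ethyl}deca-2,6,9-trien-1-yl 2-methylpropanoate | CC(C)(C)[Si](C)(C)OCC/C(COC(=O)C(C)C)=C\CC/C(COC(C)=O)=C\[C@H](C=C)O | intermediate
28 | 2-(bromomethyl)prop-2-enoic acid | C=C(CBr)C(=O)O | starting material
29 | (2E,6E,8S)-6-(acetoxymethyl)-8-{[2-(bromomethyl)prop-2-enoyl]oxy}-2-{2-[(tert-butyldimethylsilyl)oxy]ethyl}deca-2,6,9-trien-1-yl 2-methylpropanoate | CC(C)(C)[Si](C)(C)OCC/C(COC(=O)C(C)C)=C\CC/C(COC(C)=O)=C\[C@H](C=C)OC(=O)C(=C)CBr | intermediate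
30 | (2E,6E)-6-(acetoxymethyl)-7-[(2R)-4-(bromomethyl)-5-oxo-2,5-dihydrofuran-2-yl]-2-{2-[(tert-butyldimethylsilyl)oxy]ethyl}hepta-2,6-dien-1-yl 2-methylpropanoate | CC(C)(C)[Si](C)(C)OCC/C(COC(=O)C(C)C)=C\CC/C(COC(C)=O)=C\[C@H]1OC(=O)C(CBr)=C1 | intermediate
31 | (2E,6E)-6-(acetoxymethyl)-7-[(2R)-4-(bromomethyl)-5-oxo-2,5-dihydrofuran-2-yl]-2-(2-hydroxyethyl)hepta-2,6-dien-1-yl 2-methylpropanoate | OCC/C(COC(=O)C(C)C)=C\CC/C(COC(C)=O)=C\[C@H]1OC(=O)C(CBr)=C1 | intermediate
32 | hexabutylditin | CCCC[Sn](CCCC)(CCCC)[Sn](CCCC)(CCCC)CCCC | starting material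
33 | (2E,6E)-6-(acetoxymethyl)-2-(2-hydroxyethyl)-7-{(2R)-5-oxo-4-[(tributylstannyl)methyl]-2,5-dihydrofuran-2-yl}hepta-2,6-dien-1-yl 2-methylpropanoate | OCC/C(COC(=O)C(C)C)=C\CC/C(COC(C)=O)=C\[C@H]1OC(=O)C(C[Sn](CCCC)(CCCC)CCCC)=C1 | intermediate
34 | (2E,6E)-6-(acetoxymethyl)-2-(2-oxoethyl)-7-{(2R)-5-oxo-4-[(tributylstannyl)methyl]-2,5-dihydrofuran-2-yl}hepta-2,6-dien-1-yl 2-methylpropanoate | O=CC/C(COC(=O)C(C)C)=C\CC/C(COC(C)=O)=C\[C@H]1OC(=O)C(C[Sn](CCCC)(CCCC)CCCC)=C1 | intermediate
35 | CNP0312458.1, [(3aR,4R,6E,10E,11aR)-10-(acetoxymethyl)-4-hydroxy-3-methylidene-2-oxo-2,3,3a,4,5,8,9,11a-octahydrocyclodeca[b]furan-6-yl]methyl 2-methylpropanoate | C=C1C(=O)O[C@@H]2/C=C(/COC(C)=O)CC/C=C(/COC(=O)C(C)C)C[C@@H](O)[C@@H]12 | target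

## Step count and least certain steps

Total step count: 18. Longest linear sequence: 16 steps (steps 3–7 from 6, then steps 8–18). The iodide branch (steps 1–2) joins at step 8.

**Step 18 (key step).** Two things can go wrong.
- The electron-poor, γ-substituted stannane may react too slowly, so that oligomerisation, protodestannylation or ene-type reaction of the BF3-activated aldehyde with a ring olefin takes over.
- Ring strain rather than the open transition state may decide the aldehyde face, giving the 8-epimer.

The fallback uses established reaction types: metal-mediated Barbier addition of 3-(bromomethyl)butenolides to aldehydes, Barbier closure of ten-membered germacranolide rings, and Mitsunobu inversion. It sets out from bromo alcohol 31. Dess–Martin oxidation should give the bromo aldehyde F1. Indium powder in THF/H2O (or CrCl2 in THF) at high dilution should close the same C7–C8 bond through a closed six-membered chair transition state. With the C6 substituent trans to the metallated CH2 this is expected to give the anti product, the 8-epimer F2. Mitsunobu inversion with formic acid (PPh3, diisopropyl azodicarboxylate) should give the 8R formate F3, and methanolysis with KHCO3 in MeOH at 0 °C comes back to the route at 35. If step 18 itself delivers F2, the same two operations apply.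

**Step 16.** Zerovalent palladium may also ionise the allylic acetate, the isobutyrate or the doubly allylic C6–O bond of the lactone, or couple the product stannane with unreacted bromide. The fallback introduces tin before the ring is closed, where the two allylic termini are equivalent. It sets out from ester 29. Sodium benzenesulfinate in DMF should give the allyl sulfone F4. Bu3SnH with AIBN in benzene at 80 °C should exchange sulfonyl for tin by radical addition–fragmentation, giving the stannylmethyl acrylate F5. Ring-closing metathesis as in step 14 should give the stannyl butenolide silyl ether F6, and desilylation with HF·pyridine/pyridine in THF at 0 °C comes back to the route at 33.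

**Step 12.** Facial selectivity may be poor, because the acetate, isobutyrate and silyl ether oxygens compete with the ligand for zinc and residual magnesium salts catalyse a racemic background addition. The fallback replaces catalyst control by resolution and sets out from enal 23. Vinylmagnesium bromide 24 in THF at −78 °C should give the racemic carbinol F7. Novozym 435 (immobilised Candida antarctica lipase B) with vinyl acetate in hexane should acetylate the R enantiomer to the acetate F8, following the usual enantiopreference of lipases for secondary alcohols with one small (vinyl) and one large substituent. The unreacted S alcohol is separated, and the route is rejoined at 27, at the cost of half the material.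

**Step 17.** The C1=C10 double bond may migrate into conjugation with the new aldehyde, or the acetic acid released may protonate the stannane. The fallback reverses the order of oxidation and stannylation and sets out from 31. Oxidation at the bromide stage gives the bromo aldehyde F1, which has no acid-labile C–Sn bond and can be purified quickly. Pd2(dba)3 with 32 in THF at −20 → 0 °C then generates 34 in solution, which after filtration through Florisil and dilution with CH2Cl2 is treated directly with BF3·OEt2 at −78 °C, so the route is rejoined at 35 without isolating 34.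

## Further compounds

F1 | step 18 | (2E,6E)-6-(acetoxymethyl)-7-[(2R)-4-(bromomethyl)-5-oxo-2,5-dihydrofuran-2-yl]-2-(2-oxoethyl)hepta-2,6-dien-1-yl 2-methylpropanoate (bromo aldehyde) | O=CC/C(COC(=O)C(C)C)=C\CC/C(COC(C)=O)=C\[C@H]1OC(=O)C(CBr)=C1
F2 | step 18 | 8-epimer of 35 (6R,7R,8S) | C=C1C(=O)O[C@@H]2/C=C(/COC(C)=O)CC/C=C(/COC(=O)C(C)C)C[C@H](O)[C@@H]12
F3 | step 18 | 8-O-formyl derivative of 35 (6R,7R,8R) | C=C1C(=O)O[C@@H]2/C=C(/COC(C)=O)CC/C=C(/COC(=O)C(C)C)C[C@@H](OC=O)[C@@H]12
F4 | step 16 | (2E,6E,8S)-6-(acetoxymethyl)-8-({2-[(phenylsulfonyl)methyl]prop-2-enoyl}oxy)-2-{2-[(tert-butyldimethylsilyl)oxy]ethyl}deca-2,6,9-trien-1-yl 2-methylpropanoate (allyl sulfone) | CC(C)(C)[Si](C)(C)OCC/C(COC(=O)C(C)C)=C\CC/C(COC(C)=O)=C\[C@H](C=C)OC(=O)C(=C)CS(=O)(=O)c1ccccc1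
F5 | step 16 | (2E,6E,8S)-6-(acetoxymethyl)-8-({2-[(tributylstannyl)methyl]prop-2-enoyl}oxy)-2-{2-[(tert-butyldimethylsilyl)oxy]ethyl}deca-2,6,9-trien-1-yl 2-methylpropanoate (stannylmethyl acrylate) | CC(C)(C)[Si](C)(C)OCC/C(COC(=O)C(C)C)=C\CC/C(COC(C)=O)=C\[C@H](C=C)OC(=O)C(=C)C[Sn](CCCC)(CCCC)CCCC
F6 | step 16 | tert-butyldimethylsilyl ether of 33 (stannyl butenolide silyl ether) | CC(C)(C)[Si](C)(C)OCC/C(COC(=O)C(C)C)=C\CC/C(COC(C)=O)=C\[C@H]1OC(=O)C(C[Sn](CCCC)(CCCC)CCCC)=C1
F7 | step 12 | racemic (2E,6E)-6-(acetoxymethyl)-8-hydroxy-2-{2-[(tert-butyldimethylsilyl)oxy]ethyl}deca-2,6,9-trien-1-yl 2-methylpropanoate | CC(C)(C)[Si](C)(C)OCC/C(COC(=O)C(C)C)=C\CC/C(COC(C)=O)=C\C(C=C)O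
F8 | step 12 | (2E,6E,8R)-8-acetoxy-6-(acetoxymethyl)-2-{2-[(tert-butyldimethylsilyl)oxy]ethyl}deca-2,6,9-trien-1-yl 2-methylpropanoate | CC(C)(C)[Si](C)(C)OCC/C(COC(=O)C(C)C)=C\CC/C(COC(C)=O)=C\[C@@H](C=C)OC(C)=O
F0 | step 17 | none | none
A1 | alternative 1 | open-chain C1–C9 allylic alcohol from the nickel coupling (C1 as 1,3-dioxolane, C15 O-TBS, free C6 hydroxyl, C7 bearing CH2CO2t-Bu, C8 O-TBS, C9 O-PMB, C3 cis to C6 on C4=C5) | C1(OCCO1)CC/C(CO[Si](C)(C)C(C)(C)C)=C\[C@@H](O)[C@H](CC(=O)OC(C)(C)C)[C@H](O[Si](C)(C)C(C)(C)C)COCc1ccc(OC)cc1
A2 | alternative 2 | ten-membered dienone from the fragmentation (C8 ketone, C15 methyl ester on the E C4=C5 enoate, C14 O-TBDPS, C6 O-TBS, C7 bearing the 3-(PMB-oxy)prop-1-en-2-yl group) | [C@@H]1(O[Si](C)(C)C(C)(C)C)/C=C(/C(=O)OC)CC/C=C(/CO[Si](c2ccccc2)(c2ccccc2)C(C)(C)C)CC(=O)[C@H]1C(=C)COCc1ccc(OC)cc1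
A3 | alternative 3 | ten-membered trans-lactone without C13 (C15 O-TBS, C14 O-PMB, C8 O-TBS) | C1C(=O)O[C@@H]2/C=C(/CO[Si](C)(C)C(C)(C)C)CC/C=C(/COCc3ccc(OC)cc3)C[C@@H](O[Si](C)(C)C(C)(C)C)[C@@H]12
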